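**Plan**

Unit A is the 7-methoxycoumarin (benzene ring A) and unit B the 5,7-dihydroxycoumarin (benzene ring B).

- Cuts, in retrosynthetic order: the two O-benzyl bonds; pyranone B at O1–C2 and C3=C4 (Wittig–lactonisation) and at C4–C4a (formylation); pyranone A at C4–C4a (alkyne hydroarylation) and at its O1–C2 ester bond (propiolate); the diaryl ether at C8(A)–O (SNAr); both phenol oxygens next to the ether go back to formyl groups (Baeyer–Villiger).
- Forward order: ring B is protected and its formyl group turned into a phenol, SNAr joins it to ring A, the ring A formyl group becomes the propiolate ester, pyranone A closes first, pyranone B second, and debenzylation ends the route.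
- Enabling feature: C4a of unit A lies ortho to the oxygen-bearing C8a and para to the C7 methoxy group, so it is the nucleophilic carbon of ring A and the only one a propiolate tether on the C8a oxygen can reach.
- Protecting groups: ring B carries benzyl ethers on the two oxygens that end as free hydroxyls and a methoxymethyl (MOM) ether on the oxygen that becomes the lactone oxygen, so only one phenol with one free ortho carbon is exposed when pyranone B is built.
- Stereochemistry: the target has no stereocentre; the two cis C3=C4 bonds are fixed by the six-membered lactones.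

Key step: step 7

Assumption: benzyl bromide, chloromethyl methyl ether, mCPBA, DCC, paraformaldehyde and ethyl (triphenylphosphoranylidene)acetate are purchased reagents and carry no compound number.

**Route**

Step 1
Reactants: 1 2,4,6-trihydroxybenzaldehyde
Product: 3 2,4-bis(benzyloxy)-6-hydroxybenzaldehyde, via para-monobenzyl ether 2 (not isolated)
Conditions: BnBr (2.05 equiv), K2CO3 (2.2 equiv), DMF, 0 °C → rt
Reagents that add atoms: benzyl bromide, BrCc1ccccc1
Why: Williamson etherification should alkylate the para hydroxyl first and then one ortho hydroxyl, while the remaining ortho hydroxyl is hydrogen-bonded to the formyl oxygen, is the least nucleophilic and stays free.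

Step 2
Reactants: 3 2,4-bis(benzyloxy)-6-hydroxybenzaldehyde
Product: 4 2,4-bis(benzyloxy)-6-(methoxymethoxy)benzaldehyde
Conditions: NaH, DMF, 0 °C; MOMCl, 0 °C → rt
Reagents that add atoms: chloromethyl methyl ether, COCCl
Why: Irreversible deprotonation with NaH breaks the chelate, and Williamson-type alkylation caps the last phenol as an acetal that tolerates base, peracid and the gold step and can later be removed without touching benzyl ethers or a coumarin double bond.

Step 3
Reactants: 4 2,4-bis(benzyloxy)-6-(methoxymethoxy)benzaldehyde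
Product: 6 2,4-bis(benzyloxy)-6-(methoxymethoxy)phenol, via aryl formate 5 (not isolated)
Conditions: mCPBA, CH2Cl2, 0 °C → rt; then MeOH, Et3N (cat.), rt, argon
Reagents that add atoms: mCPBA (3-chloroperbenzoic acid), O=C(OO)c1cccc(Cl)c1
Why: Baeyer–Villiger (Dakin-type) oxidation, in which three ortho/para alkoxy donors make the aryl group migrate in the Criegee adduct, should give the formate, which methanol cleaves in the same flask.

Step 4
Reactants: 6 2,4-bis(benzyloxy)-6-(methoxymethoxy)phenol; 7 2-fluoro-3-methoxybenzaldehyde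
Product: 8 2-[2,4-bis(benzyloxy)-6-(methoxymethoxy)phenoxy]-3-methoxybenzaldehyde
Conditions: Cs2CO3, DMSO, 110 °C, argon
Reagents that add atoms: none
Why: Nucleophilic aromatic substitution by addition–elimination, in which the ortho formyl group stabilises the Meisenheimer adduct and fluoride is the best leaving group, should let the caesium phenoxide form the diaryl ether with four ortho substituents.

Step 5
Reactants: 8 2-[2,4-bis(benzyloxy)-6-(methoxymethoxy)phenoxy]-3-methoxybenzaldehyde
Product: 10 2-[2,4-bis(benzyloxy)-6-(methoxymethoxy)phenoxy]-3-methoxyphenol, via aryl formate 9 (not isolated)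
Conditions: mCPBA, CH2Cl2, rt; then MeOH, Et3N (cat.), rt
Reagents that add atoms: mCPBA (3-chloroperbenzoic acid), O=C(OO)c1cccc(Cl)c1
Why: Baeyer–Villiger oxidation, in which the ortho aryloxy donor favours aryl over hydride migration and the aldehyde is expected to react with the peracid faster than the electron-rich ring B, should give the formate, which is methanolysed in situ.

Step 6
Reactants: 10 2-[2,4-bis(benzyloxy)-6-(methoxymethoxy)phenoxy]-3-methoxyphenol; 11 propiolic acid
Product: 12 2-[2,4-bis(benzyloxy)-6-(methoxymethoxy)phenoxy]-3-methoxyphenyl prop-2-ynoate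
Conditions: DCC, DMAP (cat.), CH2Cl2, −20 → 0 °C
Reagents that add atoms: none
Why: Steglich-type carbodiimide esterification should give the aryl propiolate under near-neutral conditions at low temperature, which limits base-induced oligomerisation of the propiolate and spares the acetal.

Step 7
Reactants: 12 2-[2,4-bis(benzyloxy)-6-(methoxymethoxy)phenoxy]-3-methoxyphenyl prop-2-ynoate
Product: 13 8-[2,4-bis(benzyloxy)-6-(methoxymethoxy)phenoxy]-7-methoxy-2H-chromen-2-one
Conditions: Ph3PAuCl (5 mol %), AgSbF6 (5 mol %), ClCH2CH2Cl (0.02 M), rt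
Reagents that add atoms: none
Why: Cationic monovalent gold, formed from Ph3PAuCl by chloride abstraction with AgSbF6, binds the alkyne of 12, and C6 of the ester-bearing ring A (the future C4a) attacks the terminal alkyne carbon anti to gold in a Friedel–Crafts-type step; rearomatisation and protodeauration of the vinylgold species release the catalyst and leave the cis C3=C4 bond in the lactone. The closest known reaction type is the gold- or platinum-catalysed intramolecular hydroarylation of aryl alkynoates to coumarins. The pyranone of unit A closes in the 6-endo-dig mode with formation of the C4–C4a bond, and no stereocentre is created. The step needs attack at C6 and not ipso attack at the oxygen-bearing carbon (5-exo, spirocycle) or attack by ring B: C6 is the only unsubstituted carbon ortho to the ester oxygen and is para to the methoxy group, the carbon para to the ipso position carries no donor, and ring B could reach the alkyne only through a ring of nine or more atoms. High dilution should suppress intermolecular hydroarylation by the electron-rich ring B, and the benzyl and methoxymethyl ethers should be inert to the soft Lewis acid.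

Step 8
Reactants: 13 8-[2,4-bis(benzyloxy)-6-(methoxymethoxy)phenoxy]-7-methoxy-2H-chromen-2-one
Product: 14 8-[2,4-bis(benzyloxy)-6-hydroxyphenoxy]-7-methoxy-2H-chromen-2-one
Conditions: conc. HCl (cat.), MeOH/THF, 45 °C
Reagents that add atoms: none
Why: Acid-catalysed acetal exchange with methanol should remove the methoxymethyl group, while the benzyl ethers, the methyl ether, the diaryl ether and the lactone are stable to dilute HCl in methanol.

Step 9
Reactants: 14 8-[2,4-bis(benzyloxy)-6-hydroxyphenoxy]-7-methoxy-2H-chromen-2-one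
Product: 16 4,6-bis(benzyloxy)-2-hydroxy-3-[(7-methoxy-2-oxo-2H-chromen-8-yl)oxy]benzaldehyde, via hydroxymethyl phenol 15 (not isolated)
Conditions: MgCl2, Et3N, (CH2O)n, MeCN, reflux; then 1 M HCl
Reagents that add atoms: paraformaldehyde (formaldehyde unit), C=O
Why: Magnesium-mediated ortho-formylation (Casnati–Skattebøl) delivers formaldehyde from the magnesium phenoxide only to the ortho carbon, of which just one is free, and the hydroxymethyl intermediate should be oxidised in situ by hydride transfer to a second formaldehyde.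

Step 10
Reactants: 16 4,6-bis(benzyloxy)-2-hydroxy-3-[(7-methoxy-2-oxo-2H-chromen-8-yl)oxy]benzaldehyde
Product: 19 5,7-bis(benzyloxy)-8-[(7-methoxy-2-oxo-2H-chromen-8-yl)oxy]-2H-chromen-2-one, via E-hydroxycinnamate 17 (not isolated), via Z-hydroxycinnamate 18 (not isolated)
Conditions: Ph3P=CHCO2Et, PhNEt2, reflux (ca. 215 °C)
Reagents that add atoms: ethyl (triphenylphosphoranylidene)acetate, CCOC(=O)C=P(c1ccccc1)(c1ccccc1)c1ccccc1
Why: Wittig olefination with the stabilised ylide, followed by thermal E-to-Z isomerisation and lactonisation, is the standard way from salicylaldehydes to 3,4-unsubstituted coumarins, and only the hydroxyl next to the formyl group is free to close the ring.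

Step 11
Reactants: 19 5,7-bis(benzyloxy)-8-[(7-methoxy-2-oxo-2H-chromen-8-yl)oxy]-2H-chromen-2-one
Product: 22 5,7-dihydroxy-8-[(7-methoxy-2-oxo-2H-chromen-8-yl)oxy]-2H-chromen-2-one, via 5-benzyloxy-7-hydroxy bis-coumarin 20 (not isolated), via 7-benzyloxy-5-hydroxy bis-coumarin 21 (not isolated)
Conditions: BCl3 (1 M in CH2Cl2), C6HMe5, CH2Cl2, −78 °C; then H2O
Reagents that add atoms: none
Why: Lewis-acid debenzylation with BCl3 and pentamethylbenzene as benzyl cation scavenger should cleave both aryl benzyl ethers at −78 °C without reducing the two C3=C4 bonds, cleaving the methyl ether or C-benzylating the electron-rich ring B.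

**Compound list**

1 | 2,4,6-trihydroxybenzaldehyde | O=Cc1c(O)cc(O)cc1O | starting material
2 | 4-(benzyloxy)-2,6-dihydroxybenzaldehyde | O=Cc1c(O)cc(OCc2ccccc2)cc1O | intermediate
3 | 2,4-bis(benzyloxy)-6-hydroxybenzaldehyde | O=Cc1c(O)cc(OCc2ccccc2)cc1OCc1ccccc1 | intermediate
4 | 2,4-bis(benzyloxy)-6-(methoxymethoxy)benzaldehyde | COCOc1cc(OCc2ccccc2)cc(OCc2ccccc2)c1C=O | intermediate
5 | 2,4-bis(benzyloxy)-6-(methoxymethoxy)phenyl formate | COCOc1cc(OCc2ccccc2)cc(OCc2ccccc2)c1OC=O | intermediate
6 | 2,4-bis(benzyloxy)-6-(methoxymethoxy)phenol | COCOc1cc(OCc2ccccc2)cc(OCc2ccccc2)c1O | intermediate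
7 | 2-fluoro-3-methoxybenzaldehyde | COc1cccc(C=O)c1F | starting material
8 | 2-[2,4-bis(benzyloxy)-6-(methoxymethoxy)phenoxy]-3-methoxybenzaldehyde | COCOc1cc(OCc2ccccc2)cc(OCc2ccccc2)c1Oc1c(OC)cccc1C=O | intermediate
9 | 2-[2,4-bis(benzyloxy)-6-(methoxymethoxy)phenoxy]-3-methoxyphenyl formate | COCOc1cc(OCc2ccccc2)cc(OCc2ccccc2)c1Oc1c(OC)cccc1OC=O | intermediate
10 | 2-[2,4-bis(benzyloxy)-6-(methoxymethoxy)phenoxy]-3-methoxyphenol | COCOc1cc(OCc2ccccc2)cc(OCc2ccccc2)c1Oc1c(OC)cccc1O | intermediate
11 | propiolic acid (prop-2-ynoic acid) | C#CC(=O)O | starting material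
12 | 2-[2,4-bis(benzyloxy)-6-(methoxymethoxy)phenoxy]-3-methoxyphenyl prop-2-ynoate | COCOc1cc(OCc2ccccc2)cc(OCc2ccccc2)c1Oc1c(OC)cccc1OC(=O)C#C | intermediate
13 | 8-[2,4-bis(benzyloxy)-6-(methoxymethoxy)phenoxy]-7-methoxy-2H-chromen-2-one | COCOc1cc(OCc2ccccc2)cc(OCc2ccccc2)c1Oc1c(OC)ccc2ccc(=O)oc12 | intermediate
14 | 8-[2,4-bis(benzyloxy)-6-hydroxyphenoxy]-7-methoxy-2H-chromen-2-one | Oc1cc(OCc2ccccc2)cc(OCc2ccccc2)c1Oc1c(OC)ccc2ccc(=O)oc12 | intermediate
15 | 8-[4,6-bis(benzyloxy)-2-hydroxy-3-(hydroxymethyl)phenoxy]-7-methoxy-2H-chromen-2-one | OCc1c(O)c(Oc2c(OC)ccc3ccc(=O)oc23)c(OCc2ccccc2)cc1OCc1ccccc1 | intermediate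
16 | 4,6-bis(benzyloxy)-2-hydroxy-3-[(7-methoxy-2-oxo-2H-chromen-8-yl)oxy]benzaldehyde | O=Cc1c(O)c(Oc2c(OC)ccc3ccc(=O)oc23)c(OCc2ccccc2)cc1OCc1ccccc1 | intermediate
17 | ethyl (E)-3-{4,6-bis(benzyloxy)-2-hydroxy-3-[(7-methoxy-2-oxo-2H-chromen-8-yl)oxy]phenyl}prop-2-enoate | CCOC(=O)/C=C/c1c(O)c(Oc2c(OC)ccc3ccc(=O)oc23)c(OCc2ccccc2)cc1OCc1ccccc1 | intermediate
18 | ethyl (Z)-3-{4,6-bis(benzyloxy)-2-hydroxy-3-[(7-methoxy-2-oxo-2H-chromen-8-yl)oxy]phenyl}prop-2-enoate | CCOC(=O)/C=C\c1c(O)c(Oc2c(OC)ccc3ccc(=O)oc23)c(OCc2ccccc2)cc1OCc1ccccc1 | intermediate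
19 | 5,7-bis(benzyloxy)-8-[(7-methoxy-2-oxo-2H-chromen-8-yl)oxy]-2H-chromen-2-one | COc1ccc2ccc(=O)oc2c1Oc1c(OCc2ccccc2)cc(OCc2ccccc2)c2ccc(=O)oc12 | intermediate
20 | 5-(benzyloxy)-7-hydroxy-8-[(7-methoxy-2-oxo-2H-chromen-8-yl)oxy]-2H-chromen-2-one | COc1ccc2ccc(=O)oc2c1Oc1c(O)cc(OCc2ccccc2)c2ccc(=O)oc12 | intermediate
21 | 7-(benzyloxy)-5-hydroxy-8-[(7-methoxy-2-oxo-2H-chromen-8-yl)oxy]-2H-chromen-2-one | COc1ccc2ccc(=O)oc2c1Oc1c(OCc2ccccc2)cc(O)c2ccc(=O)oc12 | intermediate
22 | 5,7-dihydroxy-8-[(7-methoxy-2-oxo-2H-chromen-8-yl)oxy]-2H-chromen-2-one | COc1ccc2ccc(=O)oc2c1Oc1c(O)cc(O)c2ccc(=O)oc12 | target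

**Count and risks**

Total step count: 11. Longest linear sequence: 11 steps (1 → 22).

Steps most likely to fail:

Step 4. Substitution at a fluorine-bearing carbon flanked by formyl and methoxy groups, by a phenoxide with two ortho substituents, may be too slow, so that air oxidation of the electron-rich phenoxide or thermal decay of the aldehyde takes over. The fallback sets out from phenol 6 and replaces SNAr by metal-free arylation with a diaryliodonium salt. Purchased 2-iodo-3-methoxybenzaldehyde would be oxidised with mCPBA and TsOH·H2O in MeCN and coupled in the same flask with 1,3,5-trimethoxybenzene to give (2-formyl-6-methoxyphenyl)(2,4,6-trimethoxyphenyl)iodonium 4-methylbenzenesulfonate F1. The potassium salt of 6 (t-BuOK, THF, 0 °C → rt) should then take over the formyl-methoxyphenyl group by ligand coupling, the trimethoxyphenyl group staying on iodine. This reaction type tolerates heavily ortho-substituted partners, and the fallback comes back to the route at aldehyde 8.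

Step 7. Intermolecular hydroarylation of the gold-bound alkyne by ring B of a second molecule, hydration or oligomerisation of the terminal alkyne, or acid-induced loss of the methoxymethyl group before ring closure may erode the cyclisation. The fallback sets out from phenol 10 and builds pyranone A without the alkyne. MgCl2/Et3N/paraformaldehyde in refluxing MeCN would pass through 2-[2,4-bis(benzyloxy)-6-(methoxymethoxy)phenoxy]-6-(hydroxymethyl)-3-methoxyphenol F2 and formylate the only free ortho carbon to give 3-[2,4-bis(benzyloxy)-6-(methoxymethoxy)phenoxy]-2-hydroxy-4-methoxybenzaldehyde F3. Wittig reaction with Ph3P=CHCO2Et in refluxing PhNEt2 would then give ethyl (E)-3-{3-[2,4-bis(benzyloxy)-6-(methoxymethoxy)phenoxy]-2-hydroxy-4-methoxyphenyl}prop-2-enoate F4, which isomerises to ethyl (Z)-3-{3-[2,4-bis(benzyloxy)-6-(methoxymethoxy)phenoxy]-2-hydroxy-4-methoxyphenyl}prop-2-enoate F5 and lactonises. The fallback comes back to the route at coumarin 13.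

Step 9. Formylation may stall because the magnesium phenoxide is crowded by the neighbouring aryloxy group and the reacting carbon is flanked by a benzyloxy group, or the hydroxymethyl stage may condense to diarylmethanes before it is oxidised. The fallback sets out from phenol 14 and closes pyranone B at carbon as in step 7. Esterification with propiolic acid 11 (DCC, DMAP cat., CH2Cl2, −20 → 0 °C) would give 3,5-bis(benzyloxy)-2-[(7-methoxy-2-oxo-2H-chromen-8-yl)oxy]phenyl prop-2-ynoate F6. Ph3PAuCl/AgSbF6 in dilute ClCH2CH2Cl at rt should then effect 6-endo-dig hydroarylation at the only free ortho carbon, which is para to one benzyloxy group and ortho to the other. The fallback bypasses 16 and comes back to the route at bis-coumarin 19.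

**Further compounds**

F1 | step 4 | (2-formyl-6-methoxyphenyl)(2,4,6-trimethoxyphenyl)iodonium 4-methylbenzenesulfonate | COc1cccc(C=O)c1[I+]c1c(OC)cc(OC)cc1OC.Cc1ccc(cc1)S(=O)(=O)[O-]
F2 | step 7 | 2-[2,4-bis(benzyloxy)-6-(methoxymethoxy)phenoxy]-6-(hydroxymethyl)-3-methoxyphenol | COCOc1cc(OCc2ccccc2)cc(OCc2ccccc2)c1Oc1c(OC)ccc(CO)c1O
F3 | step 7 | 3-[2,4-bis(benzyloxy)-6-(methoxymethoxy)phenoxy]-2-hydroxy-4-methoxybenzaldehyde | COCOc1cc(OCc2ccccc2)cc(OCc2ccccc2)c1Oc1c(OC)ccc(C=O)c1O
F4 | step 7 | ethyl (E)-3-{3-[2,4-bis(benzyloxy)-6-(methoxymethoxy)phenoxy]-2-hydroxy-4-methoxyphenyl}prop-2-enoate | CCOC(=O)/C=C/c1ccc(OC)c(Oc2c(OCOC)cc(OCc3ccccc3)cc2OCc2ccccc2)c1O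
F5 | step 7 | ethyl (Z)-3-{3-[2,4-bis(benzyloxy)-6-(methoxymethoxy)phenoxy]-2-hydroxy-4-methoxyphenyl}prop-2-enoate | CCOC(=O)/C=C\c1ccc(OC)c(Oc2c(OCOC)cc(OCc3ccccc3)cc2OCc2ccccc2)c1O
F6 | step 9 | 3,5-bis(benzyloxy)-2-[(7-methoxy-2-oxo-2H-chromen-8-yl)oxy]phenyl prop-2-ynoate | C#CC(=O)Oc1cc(OCc2ccccc2)cc(OCc2ccccc2)c1Oc1c(OC)ccc2ccc(=O)oc12
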